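Ring A (cyclohexane C5–C10) is closed by forming the C9–C10 bond in an intramolecular Nozaki–Hiyama–Kishi allylation. The homoallylic alcohol motif C9(O)–C10(CH3)(C1=C2) of ring A is read as a C9 aldehyde attacked by the γ-carbon C10 of a Z-allylchromium unit at C2. One operation closes the carbocycle and sets the quaternary C10 and the C9 carbinol. The precursor is the preformed cis α-methylene-γ-lactone (ring B) carrying the C9 aldehyde on C8 and, on C7, a chain holding the C6 isobutyrate, the C5 isopropenyl group and the Z-allylic chloride. A dihydropyran masks O6 and C2 until one acylative ring opening releases both.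

Key step: step 9

Remark: elemane numbering is used for all intermediates (C1H=C2H2 vinyl and C14 methyl on C10; C3H2=C4–C15 on C5; C11(=C13H2)–C12(=O) lactone; ring A = carbocycle C5–C10, ring B = lactone). Compounds 1, 2, 6, 11 and 14 (60 wt% aqueous solution) are taken as commercial.

Step 1
Reactants: 1 (R)-2,2-dimethyl-1,3-dioxolane-4-carbaldehyde; 2 2,4-dimethylpenta-1,3-diene
Product: 5 (1S)-1-[(4R)-2,2-dimethyl-1,3-dioxolan-4-yl]-3-methyl-2-(prop-1-en-2-yl)but-3-en-1-ol, via potassium 2,4-dimethylpentadienide 3 (not isolated), via pentadienyl pinacol boronate 4 (not isolated)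
Conditions: 2, n-BuLi, KOt-Bu, THF, −78 to 0 °C; i-PrOBpin, −78 °C; then 1, −78 °C to rt; H2O
Reagents that add atoms: none
Why: Superbase metalation of 2 gives 3, borylation at the terminus gives allylic boronate 4, and 4 adds through its central carbon in a closed six-membered allylboration transition state to the Felkin–Anh face of the α-alkoxy aldehyde, which should set the (S)-carbinol (future C6) anti to the dioxolane oxygen; the carbon bearing the two identical isopropenyl groups is not yet a stereocentre, and the minor syn isomer should be separable by chromatography.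

Step 2
Reactants: 5; 6 allyl bromide
Product: 7 (4R)-4-[(1S)-1-(allyloxy)-3-methyl-2-(prop-1-en-2-yl)but-3-en-1-yl]-2,2-dimethyl-1,3-dioxolane
Conditions: NaH, n-Bu4NI (cat.), THF/DMF, 0 °C to rt
Reagents that add atoms: none
Why: Williamson ether synthesis on the sodium alkoxide with a reactive allylic halide leaves the carbinol configuration and the acetonide untouched.

Step 3
Reactants: 7
Product: 8 (2S,3S)-2-[(4R)-2,2-dimethyl-1,3-dioxolan-4-yl]-4-methyl-3-(prop-1-en-2-yl)-3,6-dihydro-2H-pyran (2,3-trans)
Conditions: second-generation Grubbs catalyst, RuCl2(=CHPh)(H2IMes)(PCy3) (5 mol %), CH2Cl2, 40 °C, 0.01 M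
Reagents that add atoms: none
Why: Diastereotopic-group-selective ring-closing metathesis: the ruthenium alkylidene loads on the allyl ether and should close onto the isopropenyl group that lets both ring substituents sit pseudo-equatorial in the developing half-chair, which sets C5 trans to C6 and fixes the C1=C10 alkene as Z by ring constraint.

Step 4
Reactants: 8
Product: 10 (2S,3S)-4-methyl-3-(prop-1-en-2-yl)-3,6-dihydro-2H-pyran-2-carbaldehyde, via diol 9 (not isolated)
Conditions: H5IO6, EtOAc, rt
Reagents that add atoms: none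
Why: Periodic acid hydrolyses the terminal acetonide and cleaves the liberated 1,2-diol 9 (Malaprade glycol cleavage) to the α-alkoxy aldehyde, whose α-centre C6 sits in its more stable trans arrangement to C5.

Step 5
Reactants: 10; 11 methyl acrylate
Product: 12 methyl 2-{hydroxy[(2S,3S)-4-methyl-3-(prop-1-en-2-yl)-3,6-dihydro-2H-pyran-2-yl]methyl}prop-2-enoate (both carbinol epimers)
Conditions: DABCO (1 equiv), 11 (5 equiv), MeOH, rt
Reagents that add atoms: none
Why: Morita–Baylis–Hillman reaction of an activated α-alkoxy aldehyde; the configuration of the new carbinol (C7) is irrelevant because step 6 erases it.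

Step 6
Reactants: 12
Product: 13 methyl (2Z)-2-(bromomethyl)-3-[(2R,3S)-4-methyl-3-(prop-1-en-2-yl)-3,6-dihydro-2H-pyran-2-yl]prop-2-enoate
Conditions: NBS, Me2S, CH2Cl2, 0 °C to rt
Reagents that add atoms: N-bromosuccinimide, O=C1CCC(=O)N1Br
Why: Corey–Kim-type activation of the allylic alcohol and SN2′ delivery of bromide with allylic transposition should give the thermodynamically preferred (Z)-2-(bromomethyl)enoate, and the sulfonium reagent does not attack the other alkenes.

Step 7
Reactants: 13; 14 dimethoxyacetaldehyde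
Product: 16 (4S,5S)-5-(dimethoxymethyl)-3-methylidene-4-[(2S,3S)-4-methyl-3-(prop-1-en-2-yl)-3,6-dihydro-2H-pyran-2-yl]oxolan-2-one (4,5-cis), via syn-hydroxy ester 15 (not isolated)
Conditions: In (powder), THF/H2O (1:1), rt; then p-TsOH·H2O (cat.), CH2Cl2, rt
Reagents that add atoms: none
Why: Barbier-type indium allylation through a closed chair transition state in which the Z-γ-substituent is axial gives the syn adduct (C7/C8, hence the cis lactone after acid lactonisation), and 1,3-allylic strain holds C6–H in the alkene plane so that the aldehyde should add to C7 anti to the ring C5–C6 bond, on the side of the ring oxygen.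

Step 8
Reactants: 16
Product: 18 (1S,2S,3Z)-5-chloro-1-[(2S,3S)-2-formyl-4-methylidene-5-oxooxolan-3-yl]-3-methyl-2-(prop-1-en-2-yl)pent-3-en-1-yl 2-methylpropanoate, via α-chloro ether 17 (not isolated)
Conditions: i-PrCOCl (4 equiv), ZnCl2 (0.2 equiv), CH2Cl2, −20 to 0 °C; then aq. NaHCO3, THF, 0 °C
Reagents that add atoms: isobutyryl chloride, CC(C)C(=O)Cl; water, O
Why: Acylative ether cleavage: the ZnCl2-activated acid chloride acylates the ring oxygen and chloride opens the acyloxonium by SN2 attack at the primary allylic C2, which installs the C6 isobutyrate and the Z-allylic chloride at once with the ring-derived geometry, while acetal–acid chloride exchange turns the dimethyl acetal into α-chloro ether 17, hydrolysed to the C9 aldehyde on bicarbonate work-up.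

Step 9
Reactants: 18
Product: 19 (5S,6S,7S,8S,9S,10S)-9-hydroxy-6-(2-methylpropanoyloxy)elema-1,3,11(13)-trien-12,8-olide
Conditions: CrCl2 (8 equiv), LiI (0.2 equiv), DMPU/THF, rt, slow addition of 18 to 0.005 M
Reagents that add atoms: none
Why: Two equivalents of divalent chromium reduce the allylic chloride (through the iodide formed in situ) to a σ-allyl species of trivalent chromium at C2, which adds to the C9 aldehyde through its γ-carbon C10 in a closed chair Zimmerman–Traxler transition state; the closest known reaction type is the intramolecular Nozaki–Hiyama–Kishi allylation with γ,γ-disubstituted allylic halides under LiI/DMPU conditions that preserve the alkene geometry. Ring A closes by 6-exo-trig attack on C9=O (SE2′ at the allyl unit), the only carbocycle formed. C10 is controlled by the Z geometry and the C5 stereocentre: ring A forms as the chair with the C5 isopropenyl group and the C7–C11 bond equatorial, the C5 branch is axial on the chromium-containing ring, and so C14 becomes axial (cis to the isopropenyl group) and the vinyl group equatorial. C9 is controlled by the chromium bridge from C2 to O9, which requires O9 gauche to the vinyl group, that is axial and anti to the axial C8–O bond (dipole-minimised), giving the 9-OH cis to the vinyl group and trans to the lactone oxygen. The step needs γ- over α-attack (α would give an eight-membered ring), aldehyde over lactone and ester chemoselectivity (inherent to organochromium reagents), and cyclisation over intermolecular coupling (high dilution). It also needs retention of the Z geometry, which the LiI/DMPU protocol and the fast six-membered ring closure should secure.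

Step 10
Reactants: 19
Product: 20 (5S,6S,7S,8S,9S,10S)-9,15-dihydroxy-6-(2-methylpropanoyloxy)elema-1,3,11(13)-trien-12,8-olide
Conditions: SeO2 (0.5 equiv), t-BuOOH (2 equiv), CH2Cl2, rt
Reagents that add atoms: selenium dioxide, O=[Se]=O; tert-butyl hydroperoxide, CC(C)(C)OO
Why: Allylic oxidation by ene reaction and [2,3]-sigmatropic shift should occur only at the 1,1-disubstituted C3=C4 alkene and at its methyl group (C15) in preference to the C5 methine, because the vinyl group has no allylic hydrogen and the lactone methylene is electron-poor.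

Step 11
Reactants: 20
Product: 21 (5S,6S,7S,8S,9S,10S)-9,15-diacetoxy-6-(2-methylpropanoyloxy)elema-1,3,11(13)-trien-12,8-olide (CNP0500052.1)
Conditions: Ac2O, pyridine, DMAP (cat.), CH2Cl2, rt
Reagents that add atoms: acetic anhydride, CC(=O)OC(C)=O
Why: DMAP-catalysed acylation should esterify both the primary allylic C15–OH and the hindered secondary C9–OH without touching the stereocentres or the Michael acceptor.

Compound list
1 | (R)-2,2-dimethyl-1,3-dioxolane-4-carbaldehyde | O=C[C@H]1COC(C)(C)O1 | starting material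
2 | 2,4-dimethylpenta-1,3-diene | CC(C)=CC(C)=C | starting material
3 | potassium 2,4-dimethylpentadienide | [K+].[CH2-]C(C)=CC(C)=C | intermediate
4 | 2-(2,4-dimethylpenta-2,4-dien-1-yl)-4,4,5,5-tetramethyl-1,3,2-dioxaborolane (alkene geometry immaterial) | C=C(C)C=C(C)CB1OC(C)(C)C(C)(C)O1 | intermediate
5 | (1S)-1-[(4R)-2,2-dimethyl-1,3-dioxolan-4-yl]-3-methyl-2-(prop-1-en-2-yl)but-3-en-1-ol | O[C@H]([C@H]1COC(C)(C)O1)C(C(C)=C)C(C)=C | intermediate
6 | allyl bromide | C=CCBr | starting material
7 | (4R)-4-[(1S)-1-(allyloxy)-3-methyl-2-(prop-1-en-2-yl)but-3-en-1-yl]-2,2-dimethyl-1,3-dioxolane | C=CCO[C@H]([C@H]1COC(C)(C)O1)C(C(C)=C)C(C)=C | intermediate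
8 | (2S,3S)-2-[(4R)-2,2-dimethyl-1,3-dioxolan-4-yl]-4-methyl-3-(prop-1-en-2-yl)-3,6-dihydro-2H-pyran | C=C(C)[C@H]1C(C)=CCO[C@@H]1[C@H]2COC(C)(C)O2 | intermediate
9 | (1R)-1-[(2S,3S)-4-methyl-3-(prop-1-en-2-yl)-3,6-dihydro-2H-pyran-2-yl]ethane-1,2-diol | C=C(C)[C@H]1C(C)=CCO[C@@H]1[C@H](O)CO | intermediate
10 | (2S,3S)-4-methyl-3-(prop-1-en-2-yl)-3,6-dihydro-2H-pyran-2-carbaldehyde | C=C(C)[C@H]1C(C)=CCO[C@@H]1C=O | intermediate
11 | methyl acrylate | C=CC(=O)OC | starting material
12 | methyl 2-{hydroxy[(2S,3S)-4-methyl-3-(prop-1-en-2-yl)-3,6-dihydro-2H-pyran-2-yl]methyl}prop-2-enoate (both carbinol epimers) | C=C(C)[C@H]1C(C)=CCO[C@@H]1C(O)C(=C)C(=O)OC | intermediate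
13 | methyl (2Z)-2-(bromomethyl)-3-[(2R,3S)-4-methyl-3-(prop-1-en-2-yl)-3,6-dihydro-2H-pyran-2-yl]prop-2-enoate | C=C(C)[C@H]1C(C)=CCO[C@@H]1/C=C(\CBr)C(=O)OC | intermediate
14 | dimethoxyacetaldehyde | COC(OC)C=O | starting material
15 | methyl (3R,4S)-4-hydroxy-5,5-dimethoxy-2-methylidene-3-[(2S,3S)-4-methyl-3-(prop-1-en-2-yl)-3,6-dihydro-2H-pyran-2-yl]pentanoate | C=C(C)[C@H]1C(C)=CCO[C@@H]1[C@H](C(=C)C(=O)OC)[C@H](O)C(OC)OC | intermediate
16 | (4S,5S)-5-(dimethoxymethyl)-3-methylidene-4-[(2S,3S)-4-methyl-3-(prop-1-en-2-yl)-3,6-dihydro-2H-pyran-2-yl]oxolan-2-one | C=C(C)[C@H]1C(C)=CCO[C@@H]1[C@H]2[C@@H](C(OC)OC)OC(=O)C2=C | intermediate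
17 | (1S,2S,3Z)-5-chloro-1-{(2S,3S)-2-[chloro(methoxy)methyl]-4-methylidene-5-oxooxolan-3-yl}-3-methyl-2-(prop-1-en-2-yl)pent-3-en-1-yl 2-methylpropanoate (both epimers at the chloro(methoxy)methyl carbon) | ClC/C=C(C)\[C@@H]([C@@H]([C@H]1[C@@H](C(Cl)OC)OC(=O)C1=C)OC(=O)C(C)C)C(C)=C | intermediate
18 | (1S,2S,3Z)-5-chloro-1-[(2S,3S)-2-formyl-4-methylidene-5-oxooxolan-3-yl]-3-methyl-2-(prop-1-en-2-yl)pent-3-en-1-yl 2-methylpropanoate | ClC/C=C(C)\[C@@H]([C@@H]([C@H]1[C@@H](C=O)OC(=O)C1=C)OC(=O)C(C)C)C(C)=C | intermediate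
19 | (5S,6S,7S,8S,9S,10S)-9-hydroxy-6-(2-methylpropanoyloxy)elema-1,3,11(13)-trien-12,8-olide | C=C[C@]1(C)[C@H](O)[C@H]2OC(=O)C(=C)[C@H]2[C@@H](OC(=O)C(C)C)[C@H]1C(C)=C | intermediate
20 | (5S,6S,7S,8S,9S,10S)-9,15-dihydroxy-6-(2-methylpropanoyloxy)elema-1,3,11(13)-trien-12,8-olide | C=C[C@]1(C)[C@H](O)[C@H]2OC(=O)C(=C)[C@H]2[C@@H](OC(=O)C(C)C)[C@H]1C(=C)CO | intermediate
21 | (5S,6S,7S,8S,9S,10S)-9,15-diacetoxy-6-(2-methylpropanoyloxy)elema-1,3,11(13)-trien-12,8-olide | C=C[C@]1(C)[C@H](OC(C)=O)[C@H]2OC(=O)C(=C)[C@H]2[C@@H](OC(=O)C(C)C)[C@H]1C(=C)COC(C)=O | target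

Total step count: 11. Longest linear sequence: 11 steps (from 1 and 2 to 21).

Steps most likely to fail

Step 9. A 1,3-metallotropic shift of the allylchromium through its C10-bound isomer could scramble the Z geometry before ring closure and erode the selectivity at C9, and intermolecular allyl transfer competes if dilution is insufficient. The fallback sets out from 18 and comes back at 19. The allylic chloride would be silylated with Me3SiSiMe3 and Pd(PPh3)4 (cat.) in THF to give the allyltrimethylsilane aldehyde F1. F1 would then be cyclised with BF3·OEt2 in CH2Cl2 at −78 °C in an intramolecular Hosomi–Sakurai reaction. Its open synclinal transition state does not depend on the alkene geometry, and the same ring A chair with C9=O anti to the axial C8–O bond should lead to 19.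

Step 8. The α-chloro ether formed from the acetal could ionise under ZnCl2 and be captured by an alkene (Prins-type closure), the activated acid chloride could acylate the isopropenyl group, or the allylic chloride could ionise and lose its Z geometry. The fallback sets out from 13 and comes back at 18. The acylative ring opening (i-PrCOCl, ZnCl2 cat., CH2Cl2, −20 °C) would be run one stage earlier on 13, which carries no acetal, to give the open-chain chloro bromo dienoate F2. Indium-mediated Barbier allylation of 14 at the far more reactive 2-(bromomethyl)acrylate terminus (the trisubstituted allylic chloride should be inert to In in aqueous THF) would give the hydroxy ester F3. Treatment with p-TsOH would give the lactone acetal F4. Hydrolysis of the acetal with LiBF4 in wet MeCN would give 18.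

Step 3. The kinetically controlled ring closure may discriminate poorly between the two diastereotopic isopropenyl groups and give a cis/trans mixture at C5. The fallback sets out from 5 and comes back at 8. Acylation of 5 with acryloyl chloride and Et3N would give the acrylate F5. Ring-closing metathesis would give the α,β-unsaturated δ-lactone F6, whose C5–H (γ to the carbonyl and allylic) should allow equilibration to the trans isomer with DBU. Reduction with i-Bu2AlH would give the Z-configured diol F7. Mitsunobu cycloetherification (PPh3, DIAD) through the primary allylic alcohol would close the dihydropyran 8.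

Further compounds
F1 | step 9 | (1S,2S)-1-[(2S,3S)-2-formyl-4-methylidene-5-oxooxolan-3-yl]-3-methyl-2-(prop-1-en-2-yl)-5-(trimethylsilyl)pent-3-en-1-yl 2-methylpropanoate (E/Z mixture) | C[Si](C)(C)CC=C(C)[C@@H]([C@@H]([C@H]1[C@@H](C=O)OC(=O)C1=C)OC(=O)C(C)C)C(C)=C
F2 | step 8 | methyl (2Z,4R,5S,6Z)-2-(bromomethyl)-8-chloro-6-methyl-4-(2-methylpropanoyloxy)-5-(prop-1-en-2-yl)octa-2,6-dienoate | ClC/C=C(C)\[C@@H]([C@@H](/C=C(\CBr)C(=O)OC)OC(=O)C(C)C)C(C)=C
F3 | step 8 | methyl (3R,4S)-3-[(1S,2S,3Z)-5-chloro-3-methyl-1-(2-methylpropanoyloxy)-2-(prop-1-en-2-yl)pent-3-en-1-yl]-4-hydroxy-5,5-dimethoxy-2-methylidenepentanoate | ClC/C=C(C)\[C@@H]([C@@H]([C@H](C(=C)C(=O)OC)[C@H](O)C(OC)OC)OC(=O)C(C)C)C(C)=C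
F4 | step 8 | (1S,2S,3Z)-5-chloro-1-[(2S,3S)-2-(dimethoxymethyl)-4-methylidene-5-oxooxolan-3-yl]-3-methyl-2-(prop-1-en-2-yl)pent-3-en-1-yl 2-methylpropanoate | ClC/C=C(C)\[C@@H]([C@@H]([C@H]1[C@@H](C(OC)OC)OC(=O)C1=C)OC(=O)C(C)C)C(C)=C
F5 | step 3 | (1S)-1-[(4R)-2,2-dimethyl-1,3-dioxolan-4-yl]-3-methyl-2-(prop-1-en-2-yl)but-3-en-1-yl prop-2-enoate | C=CC(=O)O[C@H]([C@H]1COC(C)(C)O1)C(C(C)=C)C(C)=C
F6 | step 3 | (5S,6S)-6-[(4R)-2,2-dimethyl-1,3-dioxolan-4-yl]-4-methyl-5-(prop-1-en-2-yl)-5,6-dihydro-2H-pyran-2-one | C=C(C)[C@H]1C(C)=CC(=O)O[C@@H]1[C@H]2COC(C)(C)O2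
F7 | step 3 | (2Z,4S,5S)-5-[(4R)-2,2-dimethyl-1,3-dioxolan-4-yl]-3-methyl-4-(prop-1-en-2-yl)pent-2-ene-1,5-diol | OC/C=C(C)\[C@@H]([C@H](O)[C@H]1COC(C)(C)O1)C(C)=C
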